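**Strategy.** The route rests on disconnecting the C3–O bond of the dihydrofuran ring (O1, C2, C3, C3a, C7a) as a lactone. C3 is benzylic and para, through C3a, to the C6 hydroxyl, and the side-chain carbon that carries the acetate sits on C1', cis to C3. With that carbon as a carboxylic acid, two-electron oxidation of the phenol to its para-quinone methide lets the carboxylate add to C3. One operation forms the C3–O bond, a cis-fused α-methylene γ-lactone and the C3 stereocentre. The precursor is the (2S)-2-(dihydrobenzofuran-2-yl)acrylic acid 15 with free C6 phenol and C5 acetyl, made by Stille prenylation, Shi epoxidation and phenoxide cyclisation.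

Key step: step 11

Assumption: atoms are numbered as in 1-benzofuran (O1, C2, C3, C3a, C4 to C7, C7a; C1' is the side-chain carbon on C2), and the D-fructose-derived Shi ketone is taken to give the (R)-oxirane from the prenyl group, as it does with other trisubstituted alkenes.

Step 1
Reactants: 1 2,4-dihydroxyacetophenone
Product: 2 1-(5-bromo-2,4-dihydroxyphenyl)ethanone
Conditions: N-bromosuccinimide (1.0 equiv), MeCN, 0 °C → rt
Reagents that add atoms: N-bromosuccinimide, O=C1CCC(=O)N1Br
Why: Electrophilic aromatic bromination should go to C5, which is para to the chelated 2-hydroxyl, ortho to the 4-hydroxyl and less crowded than C3 between the two oxygens, so the halogen marks the carbon that must carry the prenyl group (direct C-prenylation would favour C3).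

Step 2
Reactants: 2 1-(5-bromo-2,4-dihydroxyphenyl)ethanone
Product: 3 1-{5-bromo-2-hydroxy-4-[(triisopropylsilyl)oxy]phenyl}ethanone
Conditions: i-Pr3SiCl, imidazole, DMF, rt
Reagents that add atoms: chlorotriisopropylsilane, CC(C)[Si](Cl)(C(C)C)C(C)C
Why: Imidazole-promoted silyl ether formation is selective for the 4-hydroxyl because the 2-hydroxyl is held in a hydrogen bond to the acetyl carbonyl and is shielded from the bulky silyl chloride.

Step 3
Reactants: 3 1-{5-bromo-2-hydroxy-4-[(triisopropylsilyl)oxy]phenyl}ethanone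
Product: 4 1-{5-bromo-2-(methoxymethoxy)-4-[(triisopropylsilyl)oxy]phenyl}ethanone
Conditions: MeOCH2Cl, i-Pr2NEt, CH2Cl2, 0 → 40 °C
Reagents that add atoms: chloromethyl methyl ether, COCCl
Why: Williamson-type O-alkylation caps the chelated phenol as a methoxymethyl acetal, which tolerates fluoride, base and the oxidants used later and is removed by dilute acid.

Step 4
Reactants: 4 1-{5-bromo-2-(methoxymethoxy)-4-[(triisopropylsilyl)oxy]phenyl}ethanone; 5 tributyl(3-methylbut-2-en-1-yl)stannane
Product: 6 1-{2-(methoxymethoxy)-5-(3-methylbut-2-en-1-yl)-4-[(triisopropylsilyl)oxy]phenyl}ethanone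
Conditions: Pd(PPh3)4 (5 mol%), DMF, 100 °C
Reagents that add atoms: tributyl(3-methylbut-2-en-1-yl)stannane (5), CC(C)=CC[Sn](CCCC)(CCCC)CCCC
Why: Stille cross-coupling of the aryl bromide with the prenylstannane transfers the allyl group through its unsubstituted carbon, which fixes the linear prenyl chain at the brominated carbon and leaves ketone, acetal and silyl ether untouched.

Step 5
Reactants: 6 1-{2-(methoxymethoxy)-5-(3-methylbut-2-en-1-yl)-4-[(triisopropylsilyl)oxy]phenyl}ethanone
Product: 7 1-{5-{[(2R)-3,3-dimethyloxiran-2-yl]methyl}-2-(methoxymethoxy)-4-[(triisopropylsilyl)oxy]phenyl}ethanone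
Conditions: 1,2:4,5-di-O-isopropylidene-β-D-erythro-2,3-hexodiulo-2,6-pyranose (0.3 equiv), KHSO5 (as 2KHSO5·KHSO4·K2SO4), K2CO3, n-Bu4NHSO4, MeCN/CH2(OMe)2/aq. Na2B4O7 buffer, 0 °C
Reagents that add atoms: potassium peroxymonosulfate, [K+].[O-]S(=O)(=O)OO
Why: Shi asymmetric epoxidation of the trisubstituted alkene through the spiro transition state of the chiral dioxirane should give the (R)-oxirane, and with both phenols masked neither phenoxide oxidation nor Dakin-type cleavage of the aryl ketone can compete.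

Step 6
Reactants: 7 1-{5-{[(2R)-3,3-dimethyloxiran-2-yl]methyl}-2-(methoxymethoxy)-4-[(triisopropylsilyl)oxy]phenyl}ethanone
Product: 9 1-[(2S)-2-(2-hydroxypropan-2-yl)-6-(methoxymethoxy)-2,3-dihydro-1-benzofuran-5-yl]ethanone, via epoxy phenoxide 8 (not isolated)
Conditions: n-Bu4NF (1.2 equiv), THF, 0 → 40 °C
Reagents that add atoms: none
Why: Fluoride cleaves the aryl silyl ether and the freed phenoxide opens the epoxide by 5-exo-tet SN2 attack at the secondary carbon with inversion, so the (R)-oxirane becomes the (S)-configured C2 of the dihydrobenzofuran.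

Step 7
Reactants: 9 1-[(2S)-2-(2-hydroxypropan-2-yl)-6-(methoxymethoxy)-2,3-dihydro-1-benzofuran-5-yl]ethanone
Product: 11 1-[(2S)-6-(methoxymethoxy)-2-(prop-1-en-2-yl)-2,3-dihydro-1-benzofuran-5-yl]ethanone, via sulfamate ester 10 (not isolated)
Conditions: methyl N-(triethylammoniosulfonyl)carbamate (2 equiv), toluene, 70 °C
Reagents that add atoms: none
Why: Burgess dehydration is a syn elimination of the tertiary sulfamate ester in which the six methyl hydrogens are favoured statistically and electronically over the single C2–H next to O1, so the isopropenyl group should form without touching the C2 stereocentre.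

Step 8
Reactants: 11 1-[(2S)-6-(methoxymethoxy)-2-(prop-1-en-2-yl)-2,3-dihydro-1-benzofuran-5-yl]ethanone
Product: 12 1-[(2S)-2-(3-hydroxyprop-1-en-2-yl)-6-(methoxymethoxy)-2,3-dihydro-1-benzofuran-5-yl]ethanone
Conditions: SeO2 (0.5 equiv), t-BuOOH (3 equiv), CH2Cl2, rt
Reagents that add atoms: selenium dioxide, O=[Se]=O; tert-butyl hydroperoxide, CC(C)(C)OO
Why: Riley allylic oxidation (ene reaction at the terminal CH2, then 2,3-sigmatropic shift) should hydroxylate the methyl group of the 1,1-disubstituted alkene in preference to the hindered tertiary C2–H, and at room temperature the aryl methyl ketone is not attacked.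

Step 9
Reactants: 12 1-[(2S)-2-(3-hydroxyprop-1-en-2-yl)-6-(methoxymethoxy)-2,3-dihydro-1-benzofuran-5-yl]ethanone
Product: 14 2-[(2S)-5-acetyl-6-(methoxymethoxy)-2,3-dihydro-1-benzofuran-2-yl]prop-2-enoic acid, via enal 13 (not isolated)
Conditions: 2,2,6,6-tetramethylpiperidin-1-oxyl (cat.), PhI(OAc)2, CH2Cl2, rt; then NaClO2, NaH2PO4, 2-methyl-2-butene, t-BuOH/H2O, rt
Reagents that add atoms: sodium chlorite, [Na+].[O-]Cl=O
Why: Oxoammonium oxidation takes the allylic alcohol (and any enal from step 8) to the 2-substituted acrolein and Pinnick oxidation gives the acrylic acid under buffered conditions free of nucleophilic amines, which could otherwise open the allylic C2–O1 bond by conjugate addition and elimination.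

Step 10
Reactants: 14 2-[(2S)-5-acetyl-6-(methoxymethoxy)-2,3-dihydro-1-benzofuran-2-yl]prop-2-enoic acid
Product: 15 2-[(2S)-5-acetyl-6-hydroxy-2,3-dihydro-1-benzofuran-2-yl]prop-2-enoic acid
Conditions: 2 M HCl (aq.), THF, 40 °C
Reagents that add atoms: none
Why: Acid hydrolysis of the methoxymethyl acetal, which is accelerated by the ortho acetyl group, frees the C6 phenol while the acrylic acid and the C2–O1 ether, whose ionisation is disfavoured by the electron-poor alkene, are left alone.

Step 11
Reactants: 15 2-[(2S)-5-acetyl-6-hydroxy-2,3-dihydro-1-benzofuran-2-yl]prop-2-enoic acid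
Product: 17 (3aR,8bR)-7-acetyl-6-hydroxy-3-methylidene-3a,8b-dihydrofuro[3,2-b][1]benzofuran-2(3H)-one (cis-fused lactone between the C1' carboxyl and C3 of the benzofuran), via quinone methide 16 (not isolated)
Conditions: undivided cell, graphite anode, Pt cathode, constant current (about 2.1 F/mol), 2,6-lutidine (2 equiv), n-Bu4NPF6 (0.1 M), (CF3)2CHOH/CH2Cl2 4:1, 0 °C
Reagents that add atoms: none
Why: Proposed new method: the C6 phenol should lose two electrons and, to 2,6-lutidine, its O–H proton and one C3 proton, giving para-quinone methide 16 with an exocyclic C3=C3a bond, to which the C1' carboxylate adds at C3 with rearomatisation. The closest known reaction types are the anodic or chemical side-chain oxidation of para-alkylphenols to quinone methides with capture at the benzylic carbon by oxygen nucleophiles, and the oxidative benzylic lactonisation of 4-arylbutanoic acids; a quinone methide of the 2H-benzofuran-6-one type trapped by an acrylic acid has not been shown. The lactone ring closes in the 5-exo-trig mode onto the exocyclic C3=C3a bond. The new C3 stereocentre is controlled by the C2 centre, because the tether from C2 can reach only the face of C3 that gives the cis-fused bicycle, so C3 becomes R. The step needs oxidation of the phenol ahead of the alkene and the product, and ring closure ahead of loss of the C2 proton to the aromatic benzofuran; the electron-rich para-alkyl phenol, charge control near two electrons per molecule, the hindered non-nucleophilic buffer, the low temperature and the intramolecular trap should secure this. Should the carboxylate be oxidised first, 1,5-hydrogen transfer from C3 to the acyloxy radical leads to the same lactone.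

Step 12
Reactants: 17 (3aR,8bR)-7-acetyl-6-hydroxy-3-methylidene-3a,8b-dihydrofuro[3,2-b][1]benzofuran-2(3H)-one
Product: 18 (3aR,8bR)-6-[(tert-butyldimethylsilyl)oxy]-7-{1-[(tert-butyldimethylsilyl)oxy]ethenyl}-3-methylidene-3a,8b-dihydrofuro[3,2-b][1]benzofuran-2(3H)-one
Conditions: t-BuMe2SiOTf (3 equiv), i-Pr2NEt (5 equiv), CH2Cl2, −78 → 0 °C
Reagents that add atoms: tert-butyldimethylsilyl trifluoromethanesulfonate, CC(C)(C)[Si](C)(C)OS(=O)(=O)C(F)(F)F
Why: Silyl triflate and a hindered amine silylate the chelated phenol and turn the methyl ketone into its silyl enol ether by soft enolisation, which masks both groups against hydride in one operation while the non-nucleophilic base cannot add to the α-methylene lactone.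

Step 13
Reactants: 18 (3aR,8bR)-6-[(tert-butyldimethylsilyl)oxy]-7-{1-[(tert-butyldimethylsilyl)oxy]ethenyl}-3-methylidene-3a,8b-dihydrofuro[3,2-b][1]benzofuran-2(3H)-one
Product: 20 (2R,3R)-6-[(tert-butyldimethylsilyl)oxy]-5-{1-[(tert-butyldimethylsilyl)oxy]ethenyl}-2-(3-hydroxyprop-1-en-2-yl)-2,3-dihydro-1-benzofuran-3-ol, via lactol 19 (not isolated)
Conditions: i-Bu2AlH (4.5 equiv), CH2Cl2, −78 → −20 °C; aq. KNaC4H4O6
Reagents that add atoms: none
Why: 1,2-Selective aluminium hydride reduction of the α-methylene γ-lactone through the lactol gives the primary allylic alcohol and the C3 alcohol without breaking the C3–O bond, so the cis relationship from the key step is carried over and the silyl enol ether is inert to the hydride.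

Step 14
Reactants: 20 (2R,3R)-6-[(tert-butyldimethylsilyl)oxy]-5-{1-[(tert-butyldimethylsilyl)oxy]ethenyl}-2-(3-hydroxyprop-1-en-2-yl)-2,3-dihydro-1-benzofuran-3-ol
Product: 21 2-[(2R,3R)-6-[(tert-butyldimethylsilyl)oxy]-5-{1-[(tert-butyldimethylsilyl)oxy]ethenyl}-3-hydroxy-2,3-dihydro-1-benzofuran-2-yl]prop-2-en-1-yl acetate
Conditions: AcCl (1.1 equiv), 2,4,6-collidine, CH2Cl2, −78 °C
Reagents that add atoms: acetyl chloride, CC(=O)Cl
Why: Kinetic O-acylation at low temperature with a hindered pyridine base discriminates the unhindered primary allylic hydroxyl from the secondary benzylic C3 hydroxyl, which is flanked by the arene and the C2 substituent.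

Step 15
Reactants: 21 2-[(2R,3R)-6-[(tert-butyldimethylsilyl)oxy]-5-{1-[(tert-butyldimethylsilyl)oxy]ethenyl}-3-hydroxy-2,3-dihydro-1-benzofuran-2-yl]prop-2-en-1-yl acetate; 22 angelic acid
Product: 23 (2R,3R)-2-[3-(acetyloxy)prop-1-en-2-yl]-6-[(tert-butyldimethylsilyl)oxy]-5-{1-[(tert-butyldimethylsilyl)oxy]ethenyl}-2,3-dihydro-1-benzofuran-3-yl (2Z)-2-methylbut-2-enoate
Conditions: 22, 2,4,6-Cl3C6H2COCl, Et3N, toluene, rt; then 21, 75 °C
Reagents that add atoms: angelic acid (22), C/C=C(/C)C(=O)O
Why: Yamaguchi esterification through the mixed 2,4,6-trichlorobenzoic anhydride acylates the hindered C3 hydroxyl at the angeloyl carbonyl, and running it without a nucleophilic pyridine catalyst is the established way to keep the (Z)-alkene from isomerising to the tiglate.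

Step 16
Reactants: 23 (2R,3R)-2-[3-(acetyloxy)prop-1-en-2-yl]-6-[(tert-butyldimethylsilyl)oxy]-5-{1-[(tert-butyldimethylsilyl)oxy]ethenyl}-2,3-dihydro-1-benzofuran-3-yl (2Z)-2-methylbut-2-enoate
Product: 24 (2R,3R)-5-acetyl-2-[3-(acetyloxy)prop-1-en-2-yl]-6-hydroxy-2,3-dihydro-1-benzofuran-3-yl (2Z)-2-methylbut-2-enoate
Conditions: n-Bu4NF (2.5 equiv), AcOH (3 equiv), THF, 0 °C
Reagents that add atoms: none
Why: Buffered fluoride desilylation cleaves the aryl silyl ether and the silyl enol ether, the latter tautomerising to the methyl ketone, while acetic acid keeps the C6 phenol protonated so that it can neither expel the para-benzylic angelate nor promote acyl migration.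

**Compound list**

1 | 2,4-dihydroxyacetophenone | CC(=O)c1ccc(O)cc1O | starting material
2 | 1-(5-bromo-2,4-dihydroxyphenyl)ethanone | CC(=O)c1cc(Br)c(O)cc1O | intermediate
3 | 1-{5-bromo-2-hydroxy-4-[(triisopropylsilyl)oxy]phenyl}ethanone | CC(=O)c1cc(Br)c(O[Si](C(C)C)(C(C)C)C(C)C)cc1O | intermediate
4 | 1-{5-bromo-2-(methoxymethoxy)-4-[(triisopropylsilyl)oxy]phenyl}ethanone | CC(=O)c1cc(Br)c(O[Si](C(C)C)(C(C)C)C(C)C)cc1OCOC | intermediate
5 | tributyl(3-methylbut-2-en-1-yl)stannane | CC(C)=CC[Sn](CCCC)(CCCC)CCCC | starting material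
6 | 1-{2-(methoxymethoxy)-5-(3-methylbut-2-en-1-yl)-4-[(triisopropylsilyl)oxy]phenyl}ethanone | CC(=O)c1cc(CC=C(C)C)c(O[Si](C(C)C)(C(C)C)C(C)C)cc1OCOC | intermediate
7 | 1-{5-{[(2R)-3,3-dimethyloxiran-2-yl]methyl}-2-(methoxymethoxy)-4-[(triisopropylsilyl)oxy]phenyl}ethanone | CC(=O)c1cc(C[C@H]2OC2(C)C)c(O[Si](C(C)C)(C(C)C)C(C)C)cc1OCOC | intermediate
8 | 1-{5-{[(2R)-3,3-dimethyloxiran-2-yl]methyl}-4-hydroxy-2-(methoxymethoxy)phenyl}ethanone, present as its tetrabutylammonium phenoxide | CC(=O)c1cc(C[C@H]2OC2(C)C)c(O)cc1OCOC | intermediate (not isolated)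
9 | 1-[(2S)-2-(2-hydroxypropan-2-yl)-6-(methoxymethoxy)-2,3-dihydro-1-benzofuran-5-yl]ethanone | CC(C)(O)[C@H]1Oc2cc(OCOC)c(C(C)=O)cc2C1 | intermediate
10 | 2-[(2S)-5-acetyl-6-(methoxymethoxy)-2,3-dihydro-1-benzofuran-2-yl]propan-2-yl N-(methoxycarbonyl)sulfamate, present as its triethylammonium salt | COC(=O)NS(=O)(=O)OC(C)(C)[C@H]1Oc2cc(OCOC)c(C(C)=O)cc2C1 | intermediate (not isolated)
11 | 1-[(2S)-6-(methoxymethoxy)-2-(prop-1-en-2-yl)-2,3-dihydro-1-benzofuran-5-yl]ethanone | C=C(C)[C@H]1Oc2cc(OCOC)c(C(C)=O)cc2C1 | intermediate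
12 | 1-[(2S)-2-(3-hydroxyprop-1-en-2-yl)-6-(methoxymethoxy)-2,3-dihydro-1-benzofuran-5-yl]ethanone | C=C(CO)[C@H]1Oc2cc(OCOC)c(C(C)=O)cc2C1 | intermediate
13 | 2-[(2S)-5-acetyl-6-(methoxymethoxy)-2,3-dihydro-1-benzofuran-2-yl]prop-2-enal | C=C(C=O)[C@H]1Oc2cc(OCOC)c(C(C)=O)cc2C1 | intermediate (not isolated)
14 | 2-[(2S)-5-acetyl-6-(methoxymethoxy)-2,3-dihydro-1-benzofuran-2-yl]prop-2-enoic acid | C=C(C(=O)O)[C@H]1Oc2cc(OCOC)c(C(C)=O)cc2C1 | intermediate
15 | 2-[(2S)-5-acetyl-6-hydroxy-2,3-dihydro-1-benzofuran-2-yl]prop-2-enoic acid | C=C(C(=O)O)[C@H]1Oc2cc(O)c(C(C)=O)cc2C1 | intermediate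
16 | 2-[(2S)-5-acetyl-6-oxo-2,6-dihydro-1-benzofuran-2-yl]prop-2-enoic acid (para-quinone methide) | C=C(C(=O)O)[C@H]1OC2=CC(=O)C(C(C)=O)=CC2=C1 | intermediate (not isolated)
17 | (3aR,8bR)-7-acetyl-6-hydroxy-3-methylidene-3a,8b-dihydrofuro[3,2-b][1]benzofuran-2(3H)-one | C=C3[C@H]1Oc2cc(O)c(C(C)=O)cc2[C@H]1OC3=O | intermediate
18 | (3aR,8bR)-6-[(tert-butyldimethylsilyl)oxy]-7-{1-[(tert-butyldimethylsilyl)oxy]ethenyl}-3-methylidene-3a,8b-dihydrofuro[3,2-b][1]benzofuran-2(3H)-one | C=C3[C@H]1Oc2cc(O[Si](C)(C)C(C)(C)C)c(C(=C)O[Si](C)(C)C(C)(C)C)cc2[C@H]1OC3=O | intermediate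
19 | (3aR,8bR)-6-[(tert-butyldimethylsilyl)oxy]-7-{1-[(tert-butyldimethylsilyl)oxy]ethenyl}-3-methylidene-2,3,3a,8b-tetrahydrofuro[3,2-b][1]benzofuran-2-ol (lactol, as its aluminium alkoxide; lactol carbon unassigned) | C=C3[C@H]1Oc2cc(O[Si](C)(C)C(C)(C)C)c(C(=C)O[Si](C)(C)C(C)(C)C)cc2[C@H]1OC3O | intermediate (not isolated)
20 | (2R,3R)-6-[(tert-butyldimethylsilyl)oxy]-5-{1-[(tert-butyldimethylsilyl)oxy]ethenyl}-2-(3-hydroxyprop-1-en-2-yl)-2,3-dihydro-1-benzofuran-3-ol | C=C(CO)[C@H]1Oc2cc(O[Si](C)(C)C(C)(C)C)c(C(=C)O[Si](C)(C)C(C)(C)C)cc2[C@H]1O | intermediate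
21 | 2-[(2R,3R)-6-[(tert-butyldimethylsilyl)oxy]-5-{1-[(tert-butyldimethylsilyl)oxy]ethenyl}-3-hydroxy-2,3-dihydro-1-benzofuran-2-yl]prop-2-en-1-yl acetate | C=C(COC(C)=O)[C@H]1Oc2cc(O[Si](C)(C)C(C)(C)C)c(C(=C)O[Si](C)(C)C(C)(C)C)cc2[C@H]1O | intermediate
22 | angelic acid, (2Z)-2-methylbut-2-enoic acid | C/C=C(/C)C(=O)O | starting material
23 | (2R,3R)-2-[3-(acetyloxy)prop-1-en-2-yl]-6-[(tert-butyldimethylsilyl)oxy]-5-{1-[(tert-butyldimethylsilyl)oxy]ethenyl}-2,3-dihydro-1-benzofuran-3-yl (2Z)-2-methylbut-2-enoate | C=C(COC(C)=O)[C@H]1Oc2cc(O[Si](C)(C)C(C)(C)C)c(C(=C)O[Si](C)(C)C(C)(C)C)cc2[C@H]1OC(=O)/C(C)=C\C | intermediate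
24 | (2R,3R)-5-acetyl-2-[3-(acetyloxy)prop-1-en-2-yl]-6-hydroxy-2,3-dihydro-1-benzofuran-3-yl (2Z)-2-methylbut-2-enoate | C=C(COC(C)=O)[C@H]1Oc2cc(O)c(C(C)=O)cc2[C@H]1OC(=O)/C(C)=C\C | target

Total step count: 16. Longest linear sequence: 16 steps (1 to 24); 5 and 22 are purchased.

**Steps most likely to fail**

Step 11. The quinone methide may lose the C2 proton faster than the carboxylate closes, which aromatises the ring to a benzofuran and erases the C2 centre. The product phenol may also be oxidised a second time. The fallback uses known chemistry, sets out from 14 and comes back at 17. With the phenol still protected, 14 is treated with PhI(OAc)2 and KBr in CH2Cl2 at rt, a carboxyl-directed radical benzylic lactonisation of the kind established for 4-arylbutanoic acids. The acyloxy radical abstracts the C3 hydrogen through a six-membered transition state (the C2 hydrogen would need a five-membered one), and the benzylic position closes onto the carboxyl to give the methoxymethyl-protected cis-lactone F1. Dilute HCl in THF then removes the acetal and gives 17.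

Step 7. Elimination may run toward C2, giving the exocyclic enol ether and, from it, the 2-isopropylbenzofuran, instead of toward a methyl group. The fallback sets out from 6 and comes back at 11, making the ring, the C2 centre and the isopropenyl group together so that no dehydration is needed. SeO2/t-BuOOH oxidises the trans methyl group of 6 to the (E)-allylic alcohol F2. Methyl chloroformate and pyridine give the allylic methyl carbonate F3, and n-Bu4NF buffered with AcOH frees the phenol carbonate F4. Pd2(dba)3·CHCl3 with N,N'-bis[2-(diphenylphosphino)benzoyl]cyclohexane-1,2-diamine then effects an asymmetric Tsuji–Trost etherification, the phenoxide attacking the more substituted allyl terminus to give 11. The ligand enantiomer that delivers the (2S) product is chosen in a pilot run.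

Step 15. Acylation of the crowded C3 hydroxyl may be slow, and forcing it may isomerise the (Z)-angeloyl unit to the tiglate. The fallback sets out from 21 and comes back at 23, building the (Z)-alkene on the substrate. Compound 21 is esterified with 2-[bis(2,2,2-trifluoroethoxy)phosphoryl]propanoic acid (carbodiimide, cat. 4-dimethylaminopyridine, CH2Cl2, 0 °C) to the phosphonate ester F5. Its potassium anion (KN(SiMe3)2, 18-crown-6, THF, −78 °C) undergoes Still–Gennari olefination with acetaldehyde to give the (Z)-2-methylbut-2-enoate 23.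

**Further compounds**

F1 | step 11 | (3aR,8bR)-7-acetyl-6-(methoxymethoxy)-3-methylidene-3a,8b-dihydrofuro[3,2-b][1]benzofuran-2(3H)-one | C=C3[C@H]1Oc2cc(OCOC)c(C(C)=O)cc2[C@H]1OC3=O
F2 | step 7 | 1-{5-[(2E)-4-hydroxy-3-methylbut-2-en-1-yl]-2-(methoxymethoxy)-4-[(triisopropylsilyl)oxy]phenyl}ethanone | CC(=O)c1cc(C/C=C(\C)CO)c(O[Si](C(C)C)(C(C)C)C(C)C)cc1OCOC
F3 | step 7 | (2E)-4-{5-acetyl-4-(methoxymethoxy)-2-[(triisopropylsilyl)oxy]phenyl}-2-methylbut-2-en-1-yl methyl carbonate | CC(=O)c1cc(C/C=C(\C)COC(=O)OC)c(O[Si](C(C)C)(C(C)C)C(C)C)cc1OCOC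
F4 | step 7 | (2E)-4-[5-acetyl-2-hydroxy-4-(methoxymethoxy)phenyl]-2-methylbut-2-en-1-yl methyl carbonate | CC(=O)c1cc(C/C=C(\C)COC(=O)OC)c(O)cc1OCOC
F5 | step 15 | (2R,3R)-2-[3-(acetyloxy)prop-1-en-2-yl]-6-[(tert-butyldimethylsilyl)oxy]-5-{1-[(tert-butyldimethylsilyl)oxy]ethenyl}-2,3-dihydro-1-benzofuran-3-yl 2-[bis(2,2,2-trifluoroethoxy)phosphoryl]propanoate | C=C(COC(C)=O)[C@H]1Oc2cc(O[Si](C)(C)C(C)(C)C)c(C(=C)O[Si](C)(C)C(C)(C)C)cc2[C@H]1OC(=O)C(C)P(=O)(OCC(F)(F)F)OCC(F)(F)F
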